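**Strategy**

Everything rests on closing lactone E (C14–C17, the bond from the lactone carbonyl to the ring C/D/E junction carbon) before rings A–C exist. In cyclopentenone 9, C14 is the γ-carbon of the ring-D enone C16(=O)–C12=C13–C14; its dienolate attacks the methyl carbonate on O–C18 in a vinylogous Dieckmann condensation, giving the cis-fused lactone as a stabilised dienolate that is alkylated in the same flask at C12 with dienyl bromide 12. C12-methylation, a catalytic Diels–Alder reaction (ring B), vinylalumination/SmI2 ketyl–olefin lactonisation (ring A) and a proton-initiated C8–C14 cation–olefin closure (ring C, C13=CH2) then complete brasilianoid F.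

Key step: step 8

Remark 1 (locants used for all compounds): ring A = C1(OH)–C2–C3H2–C4(CH3)(O)–C5–C10(CH3), bridged by lactone C2–C19(=O)–O–C4; ring B = C5–C6–C7–C8(CH3)–C9–C10; ring C = C8–C9–C11–C12(CH3)–C13(=CH2)–C14; ring D = C12–C13–C14–C15(OH)–C16(=O); lactone E = C14–C17(=O)–O–C18(H)(CH3)–C15. β is the face of the C10 methyl. The SMILES strings are authoritative for configuration.

Remark 2 (assumption): the catalyst antipodes in steps 2 and 11 are assigned by analogy with the published facial models for simpler substrates; the mirror-image catalyst is used if the sense proves reversed.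

**Route**

Step 1
Reactants: 1 3-methylcyclopent-2-en-1-one; 2 acetaldehyde
Product: 5 (E)-5-ethylidene-3-methylcyclopent-2-en-1-one, via aldol adduct 3 (not isolated), via aldol mesylate 4 (not isolated)
Conditions: LDA, THF, −78 °C; MeCHO; MsCl, −78 → 0 °C; DBU, rt
Reagents that add atoms: none
Why: Kinetic deprotonation at the α′-carbon (future C15), aldol addition, mesylation and E1cB elimination (aldol condensation) should give the cross-conjugated alkylidene ketone with the thermodynamic E geometry (methyl anti to the carbonyl).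

Step 2
Reactants: 5 (E)-5-ethylidene-3-methylcyclopent-2-en-1-one
Product: 6 (2S,3R)-2,6-dimethyl-1-oxaspiro[2.4]hept-5-en-4-one
Conditions: La(O-i-Pr)3 (5 mol %), (S)-BINOL, Ph3As=O, TBHP, 4 Å MS, THF, rt
Reagents that add atoms: tert-butyl hydroperoxide CC(C)(C)OO
Why: Catalytic asymmetric nucleophilic (Weitz–Scheffer-type) epoxidation of an E-enone; the exocyclic, β-monosubstituted alkene reacts in preference to the β,β-disubstituted ring alkene, the trans relationship is retained and the La–BINOL peroxide sets C15 and C18 together.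

Step 3
Reactants: 6 (2S,3R)-2,6-dimethyl-1-oxaspiro[2.4]hept-5-en-4-one
Product: 7 (5R)-5-hydroxy-5-[(1R)-1-hydroxyethyl]-3-methylcyclopent-2-en-1-one
Conditions: HClO4 (cat.), THF/H2O, 0 °C → rt
Reagents that add atoms: water O
Why: Acid-catalysed epoxide hydrolysis; water attacks the β-carbon C18 in an SN2 sense with inversion (the α-carbon C15 is deactivated by the ketone), which gives the anti-diol required for the C15/C18 pair.

Step 4
Reactants: 7 (5R)-5-hydroxy-5-[(1R)-1-hydroxyethyl]-3-methylcyclopent-2-en-1-one
Product: 8 (1R)-1-[(1R)-1-hydroxy-4-methyl-2-oxocyclopent-3-en-1-yl]ethyl methyl carbonate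
Conditions: ClCO2Me, pyridine, CH2Cl2, −20 °C
Reagents that add atoms: methyl chloroformate COC(=O)Cl
Why: Chemoselective O-alkoxycarbonylation of the secondary alcohol; the tertiary α-keto alcohol should not react at this temperature.

Step 5
Reactants: 8 (1R)-1-[(1R)-1-hydroxy-4-methyl-2-oxocyclopent-3-en-1-yl]ethyl methyl carbonate
Product: 9 (1R)-1-[(1R)-1-(tert-butyldimethylsilyloxy)-4-methyl-2-oxocyclopent-3-en-1-yl]ethyl methyl carbonate
Conditions: TBSOTf, 2,6-lutidine, CH2Cl2, 0 °C → rt
Reagents that add atoms: tert-butyldimethylsilyl triflate CC(C)(C)[Si](C)(C)OS(=O)(=O)C(F)(F)F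
Why: Silyl triflate silylation of the tertiary alcohol; the bulky ether later shields the C15–O face of ring D and the neighbouring C14.

Step 6
Reactants: 10 (E)-3-methylpent-2-en-4-yn-1-ol
Product: 11 (E)-3-methylpenta-2,4-dien-1-ol
Conditions: H2 (1 atm), Lindlar catalyst, quinoline, EtOAc, rt
Reagents that add atoms: none
Why: Lindlar semi-hydrogenation of the terminal alkyne; the trisubstituted E-alkene is not touched.

Step 7
Reactants: 11 (E)-3-methylpenta-2,4-dien-1-ol
Product: 12 (E)-5-bromo-3-methylpenta-1,3-diene
Conditions: PBr3, Et2O, −20 °C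
Reagents that add atoms: phosphorus tribromide BrP(Br)Br
Why: SN2 bromination of the primary allylic alcohol through its phosphite ester, with retention of the alkene geometry.

Step 8
Reactants: 9 (1R)-1-[(1R)-1-(tert-butyldimethylsilyloxy)-4-methyl-2-oxocyclopent-3-en-1-yl]ethyl methyl carbonate; 12 (E)-5-bromo-3-methylpenta-1,3-diene
Product: 14 (3R,3aR,6aR)-3a-(tert-butyldimethylsilyloxy)-3,6-dimethyl-5-[(2E)-3-methylpenta-2,4-dien-1-yl]-3,3a-dihydro-1H-cyclopenta[c]furan-1,4(6aH)-dione, via lactone dienolate 13 (not isolated)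
Conditions: LiHMDS (1.1 equiv), THF, −78 → 0 °C; then 12, DMPU, 0 °C → rt
Reagents that add atoms: none
Why: LiHMDS removes a γ-proton at C14 (C15 is quaternary, so no α′-enolate can form) to give the linear dienolate O–C16=C12–C13=C14, whose γ-carbon adds to the carbonate carbonyl C17 held on O–C18 and expels methoxide. The closest known reaction types are the Dieckmann cyclisation of enolates onto tethered carbonates and the γ-acylation of Hagemann-ester-type dienolates. Ring E closes 5-exo-trig at the carbonyl with the dienolate π-bond exocyclic to the new ring, so only the cis-fused 2-oxabicyclo[3.3.0]octane can form; C14 is planar in dienolate 13 and is reprotonated in 14 under this ring-fusion control (H cis to the C15 silyl ether). γ- over α-acylation is secured thermodynamically: attack through C12 would give a bridged, non-enolisable β-keto lactone that reverts by retro-Claisen cleavage, whereas the γ-product is deprotonated to 13, the sink. The soft allylic bromide 12 then alkylates 13 at C12, the ketone α-carbon as in Hagemann's ester, because C14 is shielded by the adjacent quaternary C15–OTBS, and tautomerisation returns the enone.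

Step 9
Reactants: 14 (the C12-dienylated bicyclic lactone)
Product: 15 (3R,3aR,5R)-3a-(tert-butyldimethylsilyloxy)-3,5,6-trimethyl-5-[(2E)-3-methylpenta-2,4-dien-1-yl]-3,3a-dihydro-1H-cyclopenta[c]furan-1,4(5H)-dione
Conditions: t-BuOK, THF, −78 °C; MeI, −78 → 0 °C
Reagents that add atoms: iodomethane CI
Why: Deconjugative C-alkylation of the vinylogous β-keto lactone anion; MeI should attack C12 (C14 is blocked by C15–OTBS) from the face anti to the silyl ether, which creates the C12 quaternary centre with its methyl on the C18 face and moves the alkene to C13=C14.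

Step 10
Reactants: 16 2,4-dimethylfuran
Product: 18 (E)-2-methyl-4-oxopent-2-enal, via Z-keto enal 17 (not isolated)
Conditions: NBS, NaHCO3, acetone/H2O, −15 °C; then pyridine, rt
Reagents that add atoms: water O
Why: Oxidative ring opening of the furan (bromination, water addition, collapse of the hemiacetal) gives the cis-ene-dicarbonyl compound, which pyridine isomerises to the trans isomer.

Step 11
Reactants: 15 (the C12-quaternary dienyl butenolide); 18 (E)-2-methyl-4-oxopent-2-enal
Product: 19 Diels–Alder adduct: ring B formed as C9H(α-H, bearing C11H2–C12)–C8(CH3)=C7H–C6H2–C5H(α-H, bearing acetyl C4)–C10(β-CH3, bearing CHO = C1); rings D/E as in 15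
Conditions: (R)-o-tolyl oxazaborolidine·Tf2NH (20 mol %), CH2Cl2, −78 → −40 °C
Reagents that add atoms: none
Why: Catalytic enantioselective Diels–Alder reaction with a formyl-bound cationic oxazaborolidine; the formyl group directs C10 to the substituted diene terminus C9 and C5 to C6, the E-dienophile fixes 10-CH3 and 5-H trans, the exo-formyl/endo-acetyl transition state places C11 cis to 10-CH3, and the catalyst selects the diene face.

Step 12
Reactants: 19 (the Diels–Alder adduct); 20 methyl propiolate
Product: 21 C1 carbinol (1α-OH) bearing the 1-(methoxycarbonyl)vinyl group C2(=C3H2)–CO2Me on C1; otherwise as 19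
Conditions: DIBAL-H, NMO, 20, THF, 0 °C; then 19, 0 °C → rt
Reagents that add atoms: none
Why: Vinylalumination (hydroalumination of the propiolate to the α-alumino acrylate, then addition to the aldehyde, a Baylis–Hillman-type adduct made without amine catalysis); the aldehyde reacts in preference to the ketones, and Felkin–Anh attack anti to the bulkier C9 branch of quaternary C10 should give the 1α-alcohol.

Step 13
Reactants: 21 (the C1 carbinol with the acrylate unit)
Product: 23 ring-A lactone (C2–C19(=O)–O–C4 on the β-face, 1α-OH, 4α-CH3, 5α-H) with the C7=C8 alkene, 9α-H and 15-OTBS; ring C still open, via hydroxy ester 22 (not isolated)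
Conditions: SmI2 (2.5 equiv), t-BuOH, THF, −78 → 0 °C
Reagents that add atoms: none
Why: SmI2 ketyl–olefin cyclisation; the C4 ketyl adds 6-endo to the acrylate CH2 (C3) through a chair with the C4–O bond axial (β) to avoid a 1,3-diaxial CH3/CH3 contact with 10-CH3, the samarium enolate is protonated at C2 from the open α-face, and the 1,3-diaxial alkoxide/ester pair lactonises. Without HMPA the hindered α-silyloxy ketone C16 and the tetrasubstituted butenolide are expected to survive.

Step 14
Reactants: 23 (the ring-A lactone, 15-OTBS)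
Product: 24 15-hydroxy seco-precursor (C7=C8 alkene, butenolide C13(CH3)=C14, free 1-OH and 15-OH)
Conditions: HF·pyridine, THF, 0 °C → rt
Reagents that add atoms: none
Why: Fluoride-driven cleavage of the tertiary silyl ether; the non-basic reagent avoids α-ketol rearrangement at C15/C16 and removes the group that would hinder the approach of C8 to C14.

Step 15
Reactants: 24 (the 15-hydroxy seco-precursor)
Product: 25 brasilianoid F
Conditions: TfOH (2 equiv), HFIP/CH2Cl2, −40 → 0 °C
Reagents that add atoms: none
Why: Proton-initiated cation–olefin cyclisation terminated by the α-carbon of the α,β-unsaturated lactone, as in the acid cyclisation of geranic and farnesic esters; Markovnikov protonation at C7 gives the C8 cation, C14 attacks it equatorially from the α-face (axial β-attack is blocked by 10-CH3), which sets 8β-CH3 and C14, and the C13 cation can lose a proton only from its methyl group (C12 and C14 are quaternary), giving the exocyclic alkene.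

**Compound list**

1 | 3-methylcyclopent-2-en-1-one | CC1=CC(=O)CC1 | starting material
2 | acetaldehyde | CC=O | starting material
3 | 5-(1-hydroxyethyl)-3-methylcyclopent-2-en-1-one (aldol adduct, diastereomer mixture, formed as its lithium alkoxide) | CC(O)C1CC(C)=CC1=O | intermediate
4 | 1-(4-methyl-2-oxocyclopent-3-en-1-yl)ethyl methanesulfonate | CC(OS(C)(=O)=O)C1CC(C)=CC1=O | intermediate
5 | (E)-5-ethylidene-3-methylcyclopent-2-en-1-one | C/C=C1\CC(C)=CC1=O | intermediate
6 | (2S,3R)-2,6-dimethyl-1-oxaspiro[2.4]hept-5-en-4-one | O1[C@@H](C)[C@@]12CC(C)=CC2=O | intermediate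
7 | (5R)-5-hydroxy-5-[(1R)-1-hydroxyethyl]-3-methylcyclopent-2-en-1-one | O[C@H](C)[C@@]1(O)C(=O)C=C(C)C1 | intermediate
8 | (1R)-1-[(1R)-1-hydroxy-4-methyl-2-oxocyclopent-3-en-1-yl]ethyl methyl carbonate | COC(=O)O[C@H](C)[C@@]1(O)C(=O)C=C(C)C1 | intermediate
9 | (1R)-1-[(1R)-1-(tert-butyldimethylsilyloxy)-4-methyl-2-oxocyclopent-3-en-1-yl]ethyl methyl carbonate | COC(=O)O[C@H](C)[C@@]1(O[Si](C)(C)C(C)(C)C)C(=O)C=C(C)C1 | intermediate
10 | (E)-3-methylpent-2-en-4-yn-1-ol | C#C/C(C)=C/CO | starting material
11 | (E)-3-methylpenta-2,4-dien-1-ol | C=C/C(C)=C/CO | intermediate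
12 | (E)-5-bromo-3-methylpenta-1,3-diene | C=C/C(C)=C/CBr | intermediate
13 | lithium dienolate of (3R,3aR)-3a-(tert-butyldimethylsilyloxy)-3,6-dimethyl-3,3a-dihydro-1H-cyclopenta[c]furan-1,4(6aH)-dione (cis-fused lactone E on ring D, charge over O–C16=C12–C13=C14) | [Li+].CC1=C2C(=O)O[C@H](C)[C@@]2(O[Si](C)(C)C(C)(C)C)C([O-])=C1 | intermediate
14 | (3R,3aR,6aR)-3a-(tert-butyldimethylsilyloxy)-3,6-dimethyl-5-[(2E)-3-methylpenta-2,4-dien-1-yl]-3,3a-dihydro-1H-cyclopenta[c]furan-1,4(6aH)-dione (6a-H cis to the silyl ether) | CC1=C(C/C=C(C)/C=C)C(=O)[C@]2(O[Si](C)(C)C(C)(C)C)[C@@H](C)OC(=O)[C@H]12 | intermediate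
15 | (3R,3aR,5R)-3a-(tert-butyldimethylsilyloxy)-3,5,6-trimethyl-5-[(2E)-3-methylpenta-2,4-dien-1-yl]-3,3a-dihydro-1H-cyclopenta[c]furan-1,4(5H)-dione (12-CH3 on the C18 face, dienyl chain on the silyl ether face) | CC1=C2C(=O)O[C@H](C)[C@@]2(O[Si](C)(C)C(C)(C)C)C(=O)[C@]1(C)C/C=C(C)/C=C | intermediate
16 | 2,4-dimethylfuran | CC1=COC(C)=C1 | starting material
17 | (Z)-2-methyl-4-oxopent-2-enal | O=C/C(C)=C\C(C)=O | intermediate
18 | (E)-2-methyl-4-oxopent-2-enal | O=C/C(C)=C/C(C)=O | intermediate
19 | Diels–Alder adduct: cyclohexene ring B (C7=C8, 8-CH3) with 9α-H (C9 bears C11H2–C12), 5α-H (C5 bears acetyl C4) and 10β-CH3 (C10 bears CHO = C1); rings D/E as in 15 | CC1=C2C(=O)O[C@H](C)[C@@]2(O[Si](C)(C)C(C)(C)C)C(=O)[C@]1(C)C[C@@H]3C(C)=CC[C@H](C(C)=O)[C@@]3(C)C=O | intermediate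
20 | methyl propiolate | C#CC(=O)OC | starting material
21 | 1α-carbinol of 19 in which C1 bears C2(=C3H2)CO2Me (methyl 2-methylenepropanoate unit); C4 methyl ketone retained | CC1=C2C(=O)O[C@H](C)[C@@]2(O[Si](C)(C)C(C)(C)C)C(=O)[C@]1(C)C[C@@H]3C(C)=CC[C@H](C(C)=O)[C@@]3(C)[C@H](O)C(=C)C(=O)OC | intermediate
22 | ring-A hydroxy ester: trans-fused ring A with 1α-OH, 2β-CO2Me, 4β-OH, 4α-CH3; C7=C8 alkene; rings D/E as in 15 | CC1=C2C(=O)O[C@H](C)[C@@]2(O[Si](C)(C)C(C)(C)C)C(=O)[C@]1(C)C[C@@H]3C(C)=CC[C@H]4[C@@]3(C)[C@H](O)[C@@H](C(=O)OC)C[C@@]4(C)O | intermediate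
23 | ring-A lactone (C2–C19(=O)–O–C4, β-face) with 1α-OH, C7=C8 alkene, 9α-H, 15-OTBS; ring C open | CC1=C2C(=O)O[C@H](C)[C@@]2(O[Si](C)(C)C(C)(C)C)C(=O)[C@]1(C)C[C@@H]3C(C)=CC[C@H]4[C@@]3(C)[C@H](O)[C@@H]5C[C@@]4(C)OC5=O | intermediate
24 | 15-hydroxy analogue of 23 (seco-precursor with C7=C8 and C13(CH3)=C14) | CC1=C2C(=O)O[C@H](C)[C@@]2(O)C(=O)[C@]1(C)C[C@@H]3C(C)=CC[C@H]4[C@@]3(C)[C@H](O)[C@@H]5C[C@@]4(C)OC5=O | intermediate
25 | brasilianoid F | C=C1[C@@]2(C)C[C@H]3[C@]4(C)[C@H](O)[C@@H]5C[C@@](C)(OC5=O)[C@H]4CC[C@]3(C)[C@@]13C(=O)O[C@H](C)[C@@]3(O)C2=O | target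

**Summary**

Total step count: 15. Longest linear sequence: 12 steps (steps 1–5, 8, 9, 11–15, from compound 1).

Steps most likely to fail:

1. Step 15. The C8 cation may lose a proton faster than it is captured, may be attacked through the methyl carbon of the deconjugated (exo-methylene) tautomer of the butenolide instead of through C14, or may undergo hydride/methyl shifts. Fallback: from 24, mercury(II) triflate–N,N-dimethylaniline complex (MeCN/CH2Cl2, −20 °C; aqueous NaCl) would drive the same C8–C14 closure through a mercurinium ion, which forms irreversibly and without free Brønsted acid, giving the 7-chloromercurio derivative of brasilianoid F F1; radical demercuration (Bu3SnH, AIBN, benzene, 60 °C) would return to the route at 25.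

2. Step 11. The Lewis-basic ketone and lactone of rings D/E may sequester the catalyst, so that control of the diene face is lost. Fallback: from 15 and 18, the cycloaddition would be run with catalytic Me2AlCl (CH2Cl2, −78 °C), giving up reagent control; because rings D/E are already enantiopure the two facial adducts are diastereomers, and 19 would be separated by chromatography from the C5,C9,C10-epimeric adduct F2, rejoining the route at 19.

3. Step 13. Competitive electron transfer to the α-silyloxy ketone C16 (C15–O cleavage) or to the butenolide, and ketyl addition through a boat giving a C4 epimer that cannot lactonise. Fallback: from 21, Luche reduction (NaBH4, CeCl3, MeOH, −78 °C) of the methyl ketone would give the C4 carbinol F3 (both epimers serve). Photoredox hydrogen-atom-transfer catalysis (Ir photocatalyst, quinuclidine, Bu4N·H2PO4, MeCN, blue light) would then generate the same C4 α-oxy radical without a stoichiometric reductant; its 6-endo addition to the acrylate and lactonisation would rejoin the route at 23.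

Further compounds
F1 | step 15 | 7-(chloromercurio) derivative of brasilianoid F (C7 configuration not defined) | C=C1[C@@]2(C)C[C@H]3[C@]4(C)[C@H](O)[C@@H]5C[C@@](C)(OC5=O)[C@H]4CC([Hg]Cl)[C@]3(C)[C@@]13C(=O)O[C@H](C)[C@@]3(O)C2=O
F2 | step 11 | C5,C9,C10-epimeric Diels–Alder adduct of 15 and 18 (opposite diene face) | CC1=C2C(=O)O[C@H](C)[C@@]2(O[Si](C)(C)C(C)(C)C)C(=O)[C@]1(C)C[C@H]3C(C)=CC[C@@H](C(C)=O)[C@]3(C)C=O
F3 | step 13 | C4 carbinol of 21 (1-hydroxyethyl on C5, C4 epimer mixture) | CC1=C2C(=O)O[C@H](C)[C@@]2(O[Si](C)(C)C(C)(C)C)C(=O)[C@]1(C)C[C@@H]3C(C)=CC[C@H](C(C)O)[C@@]3(C)[C@H](O)C(=C)C(=O)OC
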